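A ratio of two rates carries this flask: each free catalyst molecule stands at a fork, one more turn or death. Gas from the held gas phase dissolves. Free catalyst joins substrate and dissolved gas into target, and target turns free catalyst into spent catalyst. Dissolved gas also decays to decomposed reagent, and it joins substrate without catalyst as uncatalysed product.

substrate 10 mM; gas phase 2.1 mM (held); free catalyst 0.25 mM; time 80 s

- the target standing at 80 s, as a percentage of the substrate charged
- concentration of dissolved gas in solution at 20 s, in percent of saturation
- the change that raises the amount of target at 80 s, in percent of the substrate charged most ("none" if none brings more than 2 percentage points) (green / teal / red / none)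
- amount of target at 80 s, in percent of the substrate charged, after teal

- green: doubling the transfer coefficient of step 1, all else as stated
- teal: doubling the amount of free catalyst, all else as stated
- red: doubling the saturation concentration of gas phase, all else as stated

- at the start none of the gas is dissolved
- run time (flask): 80 s

    gas phase ⇌ dissolved gas, rate k1*(csat - [dissolved gas]) (k1 = 0.28 /s, csat = 2.1 mM)
    substrate + dissolved gas + free catalyst → free catalyst + target (k2 = 1.8 × 10⁵ /M²/s)
    free catalyst + target → spent catalyst (k3 = 140 /M/s)
    dissolved gas → decomposed reagent (k4 = 0.021 /s)
    substrate + dissolved gas → uncatalysed product (k5 = 15 /M/s)

I first set gas supply equal to gas uptake, with the charges as they stand: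

gas = 0.653 mM

fork level = k2 × substrate × gas / k3 = 8.39 mM

The fork level is the target concentration at which a turn and a death are equally likely. Free catalyst cancels from these odds. Each turn adds a target and each death removes one, so integrating over the catalyst charge, with the fork level held fixed, gives:

target ≈ root(2 × fork level × catalyst) − (2/3) × catalyst = 18.8%

The weak link is the gas level, which assumes charged catalyst and substrate while both fall. I reforge it at catalyst 0.5 of its charge and, as a guess, substrate 0.7 of its charge:

gas = 1.04 mM, fork level = 9.39 mM, target = 20.0%

The same reckoning gives target 23.8% for teal, 23.4% for green and 29.0% for red, so I pick red. Leaving free catalyst out of the balance and taking substrate at 0.5 of its charge, I put saturation at 20 s at 74.5%.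

The forecast gives 21.5%, 71.5%, red and 25.3%, on the ground that “the plateau rises roughly with the square root of the dissolved gas level”. Its target is higher than mine and its saturation lower, but the pick is the same.

The flask gives 19.7% and 68.9%, with 23.5% after teal. The best change is red, gaining 7 percentage points against 3.9 points for teal and 3.3 points for green.

A neighbour flask charges 1.0 mM of free catalyst, all else as in the recipe. The same reckoning, at 0.5 of that charge and substrate at 0.7, puts its gas at 0.568 mM. Its fork level drops to 5.11 mM, lower than in the flask, and its target comes to 25.3%. That neighbour flask gives 26.3% of target, with 53.4% as uncatalysed product.

The constants are those of an exercise.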